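The seven-membered ring is cut at C5–C6 and C8–C9 (C1 = methyl-bearing quaternary carbon, C4 = isopropyl carbinol, C5 = ring-fusion CH, C6 = acyloxy carbon, C8 = methylidene carbon, C9 and C10 = diol carbons). The feature exploited is that C6 and C9 are both carbinol carbons in this ring: C6 is the aldol carbon of a C4 ketone, C9 sits next to the C8 methylidene. One chromium-mediated operation therefore joins a cyclopentanone carrying a C5 bromide and the C9 aldehyde with 3-bromobut-3-enal (C6–C8 plus the exocyclic CH2): Reformatsky-type aldol, then Nozaki–Hiyama–Kishi closure, a formal [4+3] annulation that sets C5, C6 and C9.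

Key step: step 8

Remark: the atom labels above are used throughout; the α-silyloxy aldehyde centre C10 is assumed not to epimerize under the neutral conditions of steps 6 and 8.

Step 1
Reactants: 1 3-methylcyclopent-2-en-1-one
Product: 2 (1R)-3-methylcyclopent-2-en-1-ol
Conditions: (S)-1-methyl-3,3-diphenyltetrahydro-1H,3H-pyrrolo[1,2-c][1,3,2]oxazaborole (10 mol %), BH3·SMe2, THF, −20 °C
Reagents that add atoms: none
Why: Corey–Bakshi–Shibata reduction, in which the oxazaborolidine–borane complex binds the ketone with the alkenyl arm as the large group and delivers hydride to one carbonyl face, which should give the (R) allylic alcohol by 1,2-reduction.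

Step 2
Reactants: 2 (1R)-3-methylcyclopent-2-en-1-ol
Product: 3 (3R)-1-methyl-3-(prop-2-en-1-yloxy)cyclopent-1-ene
Conditions: NaH, allyl bromide, Bu4NI (cat.), THF, 0 °C to rt
Reagents that add atoms: allyl bromide, C=CCBr
Why: Williamson ether synthesis on the sodium alkoxide, with no change at the stereocentre.

Step 3
Reactants: 3 (3R)-1-methyl-3-(prop-2-en-1-yloxy)cyclopent-1-ene
Product: 5 triethyl{[(1R)-1-[(1S)-1-methylcyclopent-2-en-1-yl]prop-2-en-1-yl]oxy}silane, via lithium alkoxide 4 (not isolated)
Conditions: n-BuLi, THF, −78 °C; then TESCl, −78 °C to rt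
Reagents that add atoms: chlorotriethylsilane, CC[Si](Cl)(CC)CC
Why: [2,3]-Wittig rearrangement, in which lithiation at the unsubstituted allylic OCH2 is followed by a suprafacial shift through a five-membered envelope that transfers the C–O configuration to the new quaternary C1, while the vinyl group on the carbanion carbon should sit exo (away from the ring CH2) and so set the (R) carbinol C10; the alkoxide is silylated in the same flask.

Step 4
Reactants: 5 triethyl{[(1R)-1-[(1S)-1-methylcyclopent-2-en-1-yl]prop-2-en-1-yl]oxy}silane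
Product: 6 (1R,2R,3R)-2-bromo-3-methyl-3-[(1R)-1-(triethylsilyloxy)prop-2-en-1-yl]cyclopentan-1-ol
Conditions: NBS, THF/H2O (4:1), 0 °C
Reagents that add atoms: N-bromosuccinimide, O=C1CCC(=O)N1Br; water, O
Why: Bromohydrin formation, in which the cis ring alkene should react before the hindered, inductively deactivated vinyl group and water should open the bromonium ion anti at C4, the carbon remote from the quaternary centre, so that bromine ends on C5 (both new centres are erased or inconsequential later).

Step 5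
Reactants: 6 (1R,2R,3R)-2-bromo-3-methyl-3-[(1R)-1-(triethylsilyloxy)prop-2-en-1-yl]cyclopentan-1-ol
Product: 7 (2R,3R)-2-bromo-3-methyl-3-[(1R)-1-(triethylsilyloxy)prop-2-en-1-yl]cyclopentan-1-one
Conditions: Dess–Martin periodinane, NaHCO3, CH2Cl2, 0 °C to rt
Reagents that add atoms: none
Why: Buffered Dess–Martin oxidation of the secondary alcohol should give the α-bromo ketone without touching the silyl ether or the vinyl group.

Step 6
Reactants: 7 (2R,3R)-2-bromo-3-methyl-3-[(1R)-1-(triethylsilyloxy)prop-2-en-1-yl]cyclopentan-1-one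
Product: 8 (2S)-2-[(1R,2R)-2-bromo-1-methyl-3-oxocyclopentyl]-2-(triethylsilyloxy)acetaldehyde
Conditions: O3, CH2Cl2, −78 °C; then Me2S, −78 °C to 0 °C
Reagents that add atoms: ozone, [O-][O+]=O
Why: Ozonolysis with reductive work-up cleaves the only C=C bond to the C9 aldehyde under cold, neutral conditions that leave the bromo ketone and the C10 centre untouched.

Step 7
Reactants: 9 3-bromobut-3-en-1-ol
Product: 10 3-bromobut-3-enal
Conditions: Dess–Martin periodinane, NaHCO3, CH2Cl2, 0 °C
Reagents that add atoms: none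
Why: Buffered Dess–Martin oxidation of the homoallylic alcohol; the β,γ-unsaturated aldehyde is used at once as a solution to avoid isomerization to the conjugated enal.

Step 8
Reactants: 8 (2S)-2-[(1R,2R)-2-bromo-1-methyl-3-oxocyclopentyl]-2-(triethylsilyloxy)acetaldehyde; 10 3-bromobut-3-enal (1.3 equiv)
Product: 12 (3aS,4S,5R,8S,8aS)-5,8-dihydroxy-3a-methyl-6-methylidene-4-(triethylsilyloxy)octahydroazulen-1(2H)-one, via aldol adduct 11 (not isolated)
Conditions: CrCl2 (6 equiv), LiI (cat.), THF, 0 °C to rt; then NiCl2 (5 mol %), DMF, rt, 0.005 M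
Reagents that add atoms: none
Why: Divalent chromium reduces the C5–Br bond of 8 to a trivalent chromium enolate (chromium Reformatsky reaction), which adds to the unhindered aldehyde 10 through a closed chair transition state; once nickel is added, the alkenyl bromide of 11 enters the Nozaki–Hiyama–Kishi cycle (oxidative addition to zerovalent nickel, transmetallation to chromium) and the alkenylchromium adds to the C9 aldehyde. The closest known reaction types are the chromium Reformatsky aldol of α-bromo ketones and the intramolecular Nozaki–Hiyama–Kishi cyclization, run here in one flask as a formal [4+3] annulation. The seven-membered ring closes in the second event by 7-exo-trig attack of C8 on the aldehyde carbon C9. C5 and C6 are set in the aldol, where the ring-locked (E)-enolate in a Zimmerman–Traxler chair should give the anti aldol and the aldehyde should approach C5 anti to the bulky CH(OSiEt3)CHO arm on C1 (syn to the methyl), placing the two arms trans; C9 should follow from a Felkin–Anh arrangement with the silyloxy group anti to the incoming alkenyl, which gives the cis 9,10-dioxygen pattern. The step needs the enolate to choose aldehyde 10 over the aldehyde of a second molecule of 8, and the alkenylchromium to choose the C9 aldehyde over the C4 ketone: the first is secured by the steric shielding of the C9 aldehyde (α-silyloxy, next to a quaternary carbon) and by adding nickel only after the aldol, the second by the strong aldehyde preference of alkenylchromium reagents and by high dilution.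

Step 9
Reactants: 12 (3aS,4S,5R,8S,8aS)-5,8-dihydroxy-3a-methyl-6-methylidene-4-(triethylsilyloxy)octahydroazulen-1(2H)-one
Product: 14 (3aS,4S,5R,8S,8aS)-8-hydroxy-4,5-(isopropylidenedioxy)-3a-methyl-6-methylidene-octahydroazulen-1(2H)-one, via triol 13 (not isolated)
Conditions: camphorsulfonic acid (cat.), MeOH, 0 °C; then 2,2-dimethoxypropane, acetone, rt
Reagents that add atoms: 2,2-dimethoxypropane, COC(C)(C)OC
Why: Acid-catalysed methanolysis removes the triethylsilyl ether and transketalization then locks the cis 9,10-diol as its acetonide, leaving the C6 hydroxyl (no cis neighbour) free.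

Step 10
Reactants: 14 (3aS,4S,5R,8S,8aS)-8-hydroxy-4,5-(isopropylidenedioxy)-3a-methyl-6-methylidene-octahydroazulen-1(2H)-one
Product: 15 (1R,3aS,4S,5R,8S,8aS)-4,5-(isopropylidenedioxy)-3a-methyl-6-methylidene-1-(propan-2-yl)decahydroazulene-1,8-diol
Conditions: iPrMgCl (4 equiv), CeCl3, THF, −78 °C to 0 °C
Reagents that add atoms: isopropylmagnesium chloride, CC(C)[Mg]Cl
Why: Organocerium 1,2-addition (which suppresses enolization, retro-aldol cleavage and hydride transfer), where attack on the carbonyl face opposite to the C1 methyl and the C5–C6 bond should set C4 with its hydroxyl cis to C6.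

Step 11
Reactants: 15 (1R,3aS,4S,5R,8S,8aS)-4,5-(isopropylidenedioxy)-3a-methyl-6-methylidene-1-(propan-2-yl)decahydroazulene-1,8-diol
Product: 16 (1R,3aS,4S,5R,8S,8aS)-1-hydroxy-4,5-(isopropylidenedioxy)-3a-methyl-6-methylidene-1-(propan-2-yl)decahydroazulen-8-yl 3-methylbutanoate
Conditions: 3-methylbutanoic anhydride, 4-(dimethylamino)pyridine, Et3N, CH2Cl2, rt
Reagents that add atoms: 3-methylbutanoic anhydride, CC(C)CC(=O)OC(=O)CC(C)C
Why: Nucleophilic-catalysed acylation (Steglich-type acyl transfer) of the only secondary hydroxyl, since the tertiary C4 hydroxyl is too hindered to react and the diol is masked.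

Step 12
Reactants: 16 (1R,3aS,4S,5R,8S,8aS)-1-hydroxy-4,5-(isopropylidenedioxy)-3a-methyl-6-methylidene-1-(propan-2-yl)decahydroazulen-8-yl 3-methylbutanoate
Product: 17 (1R,3aS,4S,5R,8S,8aS)-1,4,5-trihydroxy-3a-methyl-6-methylidene-1-(propan-2-yl)decahydroazulen-8-yl 3-methylbutanoate
Conditions: AcOH/H2O (4:1), 40 °C
Reagents that add atoms: none
Why: Acetal hydrolysis in aqueous acetic acid should release the cis diol while the ester, the tertiary alcohol and the allylic system survive, and no stereocentre is touched.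

Compound list
1 | 3-methylcyclopent-2-en-1-one | CC1=CC(=O)CC1 | starting material
2 | (1R)-3-methylcyclopent-2-en-1-ol | CC1=C[C@H](O)CC1 | intermediate
3 | (3R)-1-methyl-3-(prop-2-en-1-yloxy)cyclopent-1-ene | CC1=C[C@H](OCC=C)CC1 | intermediate
4 | lithium (1R)-1-[(1S)-1-methylcyclopent-2-en-1-yl]prop-2-en-1-olate | C=C[C@@H](O[Li])[C@@]1(C)CCC=C1 | intermediate
5 | triethyl{[(1R)-1-[(1S)-1-methylcyclopent-2-en-1-yl]prop-2-en-1-yl]oxy}silane | C=C[C@@H](O[Si](CC)(CC)CC)[C@@]1(C)CCC=C1 | intermediate
6 | (1R,2R,3R)-2-bromo-3-methyl-3-[(1R)-1-(triethylsilyloxy)prop-2-en-1-yl]cyclopentan-1-ol | C=C[C@@H](O[Si](CC)(CC)CC)[C@@]1(C)CC[C@@H](O)[C@@H]1Br | intermediate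
7 | (2R,3R)-2-bromo-3-methyl-3-[(1R)-1-(triethylsilyloxy)prop-2-en-1-yl]cyclopentan-1-one | C=C[C@@H](O[Si](CC)(CC)CC)[C@@]1(C)CCC(=O)[C@@H]1Br | intermediate
8 | (2S)-2-[(1R,2R)-2-bromo-1-methyl-3-oxocyclopentyl]-2-(triethylsilyloxy)acetaldehyde | O=C[C@@H](O[Si](CC)(CC)CC)[C@@]1(C)CCC(=O)[C@@H]1Br | intermediate
9 | 3-bromobut-3-en-1-ol | C=C(Br)CCO | starting material
10 | 3-bromobut-3-enal | C=C(Br)CC=O | intermediate
11 | (2S)-2-{(1S,2S)-2-[(1S)-3-bromo-1-hydroxybut-3-en-1-yl]-1-methyl-3-oxocyclopentyl}-2-(triethylsilyloxy)acetaldehyde | C=C(Br)C[C@H](O)[C@H]1C(=O)CC[C@]1(C)[C@H](O[Si](CC)(CC)CC)C=O | intermediate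
12 | (3aS,4S,5R,8S,8aS)-5,8-dihydroxy-3a-methyl-6-methylidene-4-(triethylsilyloxy)octahydroazulen-1(2H)-one | C=C1C[C@H](O)[C@@H]2[C@](C)(CCC2=O)[C@H](O[Si](CC)(CC)CC)[C@@H]1O | intermediate
13 | (3aS,4S,5R,8S,8aS)-4,5,8-trihydroxy-3a-methyl-6-methylidene-octahydroazulen-1(2H)-one | C=C1C[C@H](O)[C@@H]2[C@](C)(CCC2=O)[C@H](O)[C@@H]1O | intermediate
14 | (3aS,4S,5R,8S,8aS)-8-hydroxy-4,5-(isopropylidenedioxy)-3a-methyl-6-methylidene-octahydroazulen-1(2H)-one | C=C1C[C@H](O)[C@@H]2[C@](C)(CCC2=O)[C@@H]3OC(C)(C)O[C@@H]31 | intermediate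
15 | (1R,3aS,4S,5R,8S,8aS)-4,5-(isopropylidenedioxy)-3a-methyl-6-methylidene-1-(propan-2-yl)decahydroazulene-1,8-diol | C=C1C[C@H](O)[C@@H]2[C@](C)(CC[C@@]2(O)C(C)C)[C@@H]3OC(C)(C)O[C@@H]31 | intermediate
16 | (1R,3aS,4S,5R,8S,8aS)-1-hydroxy-4,5-(isopropylidenedioxy)-3a-methyl-6-methylidene-1-(propan-2-yl)decahydroazulen-8-yl 3-methylbutanoate | C=C1C[C@H](OC(=O)CC(C)C)[C@@H]2[C@](C)(CC[C@@]2(O)C(C)C)[C@@H]3OC(C)(C)O[C@@H]31 | intermediate
17 | (1R,3aS,4S,5R,8S,8aS)-1,4,5-trihydroxy-3a-methyl-6-methylidene-1-(propan-2-yl)decahydroazulen-8-yl 3-methylbutanoate | C=C1C[C@H](OC(=O)CC(C)C)[C@@H]2[C@](C)(CC[C@@]2(O)C(C)C)[C@H](O)[C@@H]1O | target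

Total step count: 12. Longest linear sequence: 11 steps (steps 1–6 and 8–12; step 7 prepares the second fragment).

Steps most likely to fail

Step 8 (key step). Four processes could defeat it:
- self-condensation, with the chromium enolate adding to the aldehyde of a second molecule of 8 instead of 10;
- closure of the alkenylchromium onto the C4 ketone (five-membered ring) instead of the C9 aldehyde;
- capture of the C9 aldehyde by the C6 oxygen as a six-membered hemiacetal, which would slow the ring closure;
- poor face selection at C5.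

The fallback separates the two bond formations and sets out from 7 and 10. SmI2 (THF, −78 °C) would turn 7 into its samarium enolate, which adds to 10 to give the aldol (2S,3S)-2-[(1S)-3-bromo-1-hydroxybut-3-en-1-yl]-3-methyl-3-[(1R)-1-(triethylsilyloxy)prop-2-en-1-yl]cyclopentan-1-one F1; no second aldehyde is present at this stage. Silylation of the C6 hydroxyl (TESOTf, 2,6-lutidine) would give the bis(silyl ether) (2S,3S)-2-[(1S)-3-bromo-1-(triethylsilyloxy)but-3-en-1-yl]-3-methyl-3-[(1R)-1-(triethylsilyloxy)prop-2-en-1-yl]cyclopentan-1-one F2, so that no hemiacetal can form. OsO4 (cat.), NaIO4 and 2,6-lutidine in dioxane/water should cleave the monosubstituted vinyl group in preference to the electron-poor bromoalkene and give (2S)-2-{(1S,2S)-2-[(1S)-3-bromo-1-(triethylsilyloxy)but-3-en-1-yl]-1-methyl-3-oxocyclopentyl}-2-(triethylsilyloxy)acetaldehyde F3. CrCl2 with catalytic NiCl2 in DMF at high dilution would then close the ring to (3aS,4S,5R,8S,8aS)-5-hydroxy-3a-methyl-6-methylidene-4,8-bis(triethylsilyloxy)octahydroazulen-1(2H)-one F4. Camphorsulfonic acid in methanol followed by 2,2-dimethoxypropane, as in step 9, removes both silyl groups (through 13) and returns to the route at 14.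

Step 3. The envelope transition state may discriminate poorly between exo and endo vinyl (low selectivity at C10), and a [1,2]-shift may compete. The fallback sets the two centres independently and sets out from 2. Alkylation with ICH2SnBu3 (KH, THF) would give tributyl({[(1R)-3-methylcyclopent-2-en-1-yl]oxy}methyl)stannane F5. Tin–lithium exchange with n-BuLi at −78 °C triggers a Wittig–Still [2,3] shift, which creates only the quaternary centre and should give [(1S)-1-methylcyclopent-2-en-1-yl]methanol F6. Dess–Martin oxidation would give (1S)-1-methylcyclopent-2-ene-1-carbaldehyde F7, which has no α-hydrogen. Catalytic enantioselective vinylation with Zn(CH=CH2)2 and the enantiomer of 3-exo-morpholinoisoborneol that leads to the (R) carbinol (reagent control) would give (1R)-1-[(1S)-1-methylcyclopent-2-en-1-yl]prop-2-en-1-ol F8. Silylation (TESCl, imidazole) returns to the route at 5.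

Step 10. The basic reagent may enolize the ketone or open the β-hydroxy ketone by retro-aldol cleavage, or the isopropyl group may transfer hydride. The fallback sets out from 14. Silylation of the C6 hydroxyl (TESOTf, 2,6-lutidine) would give (3aS,4S,5R,8S,8aS)-4,5-(isopropylidenedioxy)-3a-methyl-6-methylidene-8-(triethylsilyloxy)octahydroazulen-1(2H)-one F9. A samarium Barbier coupling with 2-iodopropane (SmI2, NiI2 cat., THF), in which a weakly basic alkylsamarium is formed in the flask and adds to the ketone from the same face, would give (1R,3aS,4S,5R,8S,8aS)-4,5-(isopropylidenedioxy)-3a-methyl-6-methylidene-1-(propan-2-yl)-8-(triethylsilyloxy)decahydroazulen-1-ol F10. Bu4NF removes the silyl group and returns to the route at 15.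

Further compounds
F1 | step 8 | (2S,3S)-2-[(1S)-3-bromo-1-hydroxybut-3-en-1-yl]-3-methyl-3-[(1R)-1-(triethylsilyloxy)prop-2-en-1-yl]cyclopentan-1-one | C=C(Br)C[C@H](O)[C@H]1C(=O)CC[C@]1(C)[C@H](O[Si](CC)(CC)CC)C=C
F2 | step 8 | (2S,3S)-2-[(1S)-3-bromo-1-(triethylsilyloxy)but-3-en-1-yl]-3-methyl-3-[(1R)-1-(triethylsilyloxy)prop-2-en-1-yl]cyclopentan-1-one | C=C(Br)C[C@H](O[Si](CC)(CC)CC)[C@H]1C(=O)CC[C@]1(C)[C@H](O[Si](CC)(CC)CC)C=C
F3 | step 8 | (2S)-2-{(1S,2S)-2-[(1S)-3-bromo-1-(triethylsilyloxy)but-3-en-1-yl]-1-methyl-3-oxocyclopentyl}-2-(triethylsilyloxy)acetaldehyde | C=C(Br)C[C@H](O[Si](CC)(CC)CC)[C@H]1C(=O)CC[C@]1(C)[C@H](O[Si](CC)(CC)CC)C=O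
F4 | step 8 | (3aS,4S,5R,8S,8aS)-5-hydroxy-3a-methyl-6-methylidene-4,8-bis(triethylsilyloxy)octahydroazulen-1(2H)-one | C=C1C[C@H](O[Si](CC)(CC)CC)[C@@H]2[C@](C)(CCC2=O)[C@H](O[Si](CC)(CC)CC)[C@@H]1O
F5 | step 3 | tributyl({[(1R)-3-methylcyclopent-2-en-1-yl]oxy}methyl)stannane | CC1=C[C@H](OC[Sn](CCCC)(CCCC)CCCC)CC1
F6 | step 3 | [(1S)-1-methylcyclopent-2-en-1-yl]methanol | OC[C@@]1(C)CCC=C1
F7 | step 3 | (1S)-1-methylcyclopent-2-ene-1-carbaldehyde | O=C[C@@]1(C)CCC=C1
F8 | step 3 | (1R)-1-[(1S)-1-methylcyclopent-2-en-1-yl]prop-2-en-1-ol | C=C[C@@H](O)[C@@]1(C)CCC=C1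
F9 | step 10 | (3aS,4S,5R,8S,8aS)-4,5-(isopropylidenedioxy)-3a-methyl-6-methylidene-8-(triethylsilyloxy)octahydroazulen-1(2H)-one | C=C1C[C@H](O[Si](CC)(CC)CC)[C@@H]2[C@](C)(CCC2=O)[C@@H]3OC(C)(C)O[C@@H]31
F10 | step 10 | (1R,3aS,4S,5R,8S,8aS)-4,5-(isopropylidenedioxy)-3a-methyl-6-methylidene-1-(propan-2-yl)-8-(triethylsilyloxy)decahydroazulen-1-ol | C=C1C[C@H](O[Si](CC)(CC)CC)[C@@H]2[C@](C)(CC[C@@]2(O)C(C)C)[C@@H]3OC(C)(C)O[C@@H]31
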